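**Plan**
- Cuts: the pyrone is opened at C4–C5 and O1–C2. This gives the enol of pentan-3-one (C5, C6, O1) and a benzylmalonyl unit (C2, C3, C4) that already carries the bridge CH2. Further cuts are CH2–C3, CH2–C1', the C3' prenyl bond, the O–CH3 bond and the C5' acyl bond, which lead back to phloroglucinol.
- Enabling feature: the C2' oxygen is ortho to the bridge carbon C1' and para to the C5' ketone. It can therefore hold malonyl C2 in a six-membered aryl lactone (chroman-2-one ring) and later leave as a stabilised phenoxide. C4 is activated separately as the acid chloride.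
- Forward order: the arene is completed first by acylation, bis-MOM protection, O-prenylation, Claisen–Cope shift, methylation of the ortho hydroxyl thus freed, and deprotection. The lactone ring follows (Mannich base, quinone methide, Meldrum's acid). The pyrone ring comes last, and its closure reopens the lactone ring.
- Stereochemistry: the target has no stereocentre and no stereogenic double bond. The lactone α-carbon is racemic and becomes sp2 in the last step.

Key step: step 11

Remark: the target is treated as its 4-hydroxy-2-pyrone tautomer. The enol ether geometry is lost on pyrone formation, so it is not controlled.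

Step 1
Reactants: 1 phloroglucinol; 2 isobutyryl chloride
Product: 3 2-methyl-1-(2,4,6-trihydroxyphenyl)propan-1-one (phlorisobutyrophenone)
Conditions: AlCl3 (3.5 equiv), CH2Cl2/MeNO2, 0 °C to 40 °C; aq. HCl quench
Reagents that add atoms: none
Why: Friedel–Crafts acylation of a ring with three equivalent activated positions should stop at the monoketone, because the new acyl group deactivates the product.

Step 2
Reactants: 3 phlorisobutyrophenone
Product: 4 1-[2-hydroxy-4,6-bis(methoxymethoxy)phenyl]-2-methylpropan-1-one
Conditions: MOMCl (2.2 equiv), iPr2NEt (2.5 equiv), CH2Cl2, 0 °C to rt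
Reagents that add atoms: chloromethyl methyl ether (MOMCl), COCCl
Why: In this Williamson-type acetal etherification one ortho hydroxyl stays chelated to the ketone, so two equivalents of MOMCl should cap only the para and the other ortho oxygen.

Step 3
Reactants: 4 bis-MOM ketone; 5 prenyl bromide
Product: 6 1-[2,4-bis(methoxymethoxy)-6-(3-methylbut-2-enyloxy)phenyl]-2-methylpropan-1-one
Conditions: K2CO3, acetone, reflux
Reagents that add atoms: none
Why: Williamson O-alkylation of the only free phenol with a reactive allylic bromide is expected once carbonate breaks the chelate.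

Step 4
Reactants: 6 prenyl aryl ether
Product: 9 1-[6-hydroxy-2,4-bis(methoxymethoxy)-3-(3-methylbut-2-enyl)phenyl]-2-methylpropan-1-one, via ortho-dienone 7 (not isolated), via para-dienone 8 (not isolated)
Conditions: PhNEt2, 200 °C, argon, sealed tube
Reagents that add atoms: none
Why: An aromatic Claisen rearrangement places an inverted 1,1-dimethylallyl group on the free ortho carbon (7), a Cope rearrangement carries it to the para carbon with a second inversion (8), and tautomerisation restores the phenol, so a normal prenyl group ends between the two MOM ethers while the basic solvent holds back chroman formation.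

Step 5
Reactants: 9 C-prenyl phenol
Product: 10 1-[6-methoxy-2,4-bis(methoxymethoxy)-3-(3-methylbut-2-enyl)phenyl]-2-methylpropan-1-one
Conditions: MeI, K2CO3, acetone, reflux
Reagents that add atoms: iodomethane, CI
Why: Williamson methylation of the single free hydroxyl fixes the methoxy group ortho to the ketone, a position that direct monomethylation of 3 would miss because its para hydroxyl reacts first.

Step 6
Reactants: 10 methyl ether
Product: 11 1-[2,4-dihydroxy-6-methoxy-3-(3-methylbut-2-enyl)phenyl]-2-methylpropan-1-one
Conditions: HCl (1.25 M in MeOH), rt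
Reagents that add atoms: none
Why: Acid-catalysed transacetalisation to methanol removes both MOM groups under conditions mild enough to leave the prenyl double bond unprotonated.

Step 7
Reactants: 11 prenylated dihydroxy ketone
Product: 12 1-[3-[(dimethylamino)methyl]-4,6-dihydroxy-2-methoxy-5-(3-methylbut-2-enyl)phenyl]-2-methylpropan-1-one
Conditions: 37% aq. CH2O, 40% aq. Me2NH, EtOH, rt
Reagents that add atoms: formaldehyde, C=O; dimethylamine, CNC
Why: The phenol Mannich reaction can only strike the one remaining ring CH, which lies ortho to the acidic hydroxyl para to the ketone.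

Step 8
Reactants: 12 Mannich base; 13 Meldrum's acid
Product: 16 7-hydroxy-5-methoxy-6-(2-methylpropanoyl)-8-(3-methylbut-2-enyl)-2-oxochromane-3-carboxylic acid (racemic), via quinone methide 14 (not isolated), via benzyl Meldrum's acid 15 (not isolated)
Conditions: MeCN, reflux; cold 1 M HCl wash; toluene, 85 °C
Reagents that add atoms: none
Why: Retro-Mannich loss of the amine gives ortho-quinone methide 14, Michael addition of the Meldrum's acid enolate gives 15 as its unreactive dimethylammonium salt (so the amine is never free to acylate), and after the acid wash the neighbouring phenol opens the dioxanedione with loss of acetone below the decarboxylation temperature of the half ester.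

Step 9
Reactants: 16 lactone acid
Product: 17 7-hydroxy-5-methoxy-6-(2-methylpropanoyl)-8-(3-methylbut-2-enyl)-2-oxochromane-3-carbonyl chloride (racemic)
Conditions: 1-chloro-N,N,2-trimethylprop-1-enylamine (1.05 equiv), CH2Cl2, 0 °C; solution used directly
Reagents that add atoms: 1-chloro-N,N,2-trimethylprop-1-en-1-amine, CC(C)=C(Cl)N(C)C
Why: Acid chloride formation with an α-chloroenamine runs under neutral conditions without free HCl, which spares the prenyl group, the chelated phenol and the lactone.

Step 10
Reactants: 18 pentan-3-one
Product: 19 (Z)-trimethyl(pent-2-en-3-yloxy)silane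
Conditions: TMSOTf, Et3N, CH2Cl2, 0 °C to rt; distillation
Reagents that add atoms: trimethylsilyl trifluoromethanesulfonate, C[Si](C)(C)OS(=O)(=O)C(F)(F)F
Why: Soft enolisation and O-silylation of a symmetric ketone can give only one constitution, the Z isomer should dominate under these equilibrating conditions, and the geometry is erased in step 11.

Step 11
Reactants: 17 lactone acid chloride; 19 silyl enol ether
Product: 22 6-ethyl-4-hydroxy-3-{[2,4-dihydroxy-6-methoxy-5-(2-methylpropanoyl)-3-(3-methylbut-2-enyl)phenyl]methyl}-5-methylpyran-2-one (CNP0149198.0), via acylketene 20 (not isolated), via dioxo lactone 21 (not isolated)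
Conditions: 19 (3 equiv), CH2Cl2, −78 °C; Et3N (3 equiv) dropwise, −78 °C to rt; 1 M HCl/THF work-up
Reagents that add atoms: none
Why: Proposed new method: Et3N removes HCl across the doubly activated C3–H/COCl unit of 17 to give acylketene 20, the nucleophilic carbon of 19 adds to its central carbon (C4–C5 bond), and chloride-assisted loss of the silyl group leaves the 3,5-dioxo aryl ester 21. The C6 enolate oxygen of 21 then attacks the lactone carbonyl in a 6-exo-trig addition–elimination (an E1cB loss of the phenoxide from the C3 enolate followed by capture of the new ketene by the same oxygen leads to the same bond), which forms O1–C2, closes the pyrone ring, opens the lactone ring and frees the C2' phenol. The closest known reactions are the [3+3] pyrone syntheses from silyl enol ethers and malonyl dichlorides or from ketones and chlorocarbonylketenes or bis(aryl) malonates, together with the amine-induced cyclisation of 3,5-dioxo esters; the untested element is an aryl lactone as the second acyl donor. The departing oxygen is para to the C5' ketone and so leaves as a vinylogous carboxylate, and the pyronate formed is the most stabilised anion in the flask, which should pull the transacylation forward. No stereocentre is made, since C3 of 17 and C5 of 21 both end sp2, and the symmetric ketone allows only one regiochemistry. The step needs C-acylation before O-acylation and a silent C4' hydroxyl: the first is served by having excess 19 present before the ketene is released, the second by the chelate of that hydroxyl to the ketone and by its prenyl neighbour, and any silyl ethers picked up fall off in the acidic work-up.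

**Compound list**
1 | phloroglucinol (benzene-1,3,5-triol) | Oc1cc(O)cc(O)c1 | starting material
2 | isobutyryl chloride (2-methylpropanoyl chloride) | CC(C)C(=O)Cl | starting material
3 | 2-methyl-1-(2,4,6-trihydroxyphenyl)propan-1-one | CC(C)C(=O)c1c(O)cc(O)cc1O | intermediate
4 | 1-[2-hydroxy-4,6-bis(methoxymethoxy)phenyl]-2-methylpropan-1-one | COCOc1cc(O)c(C(=O)C(C)C)c(OCOC)c1 | intermediate
5 | prenyl bromide (1-bromo-3-methylbut-2-ene) | CC(C)=CCBr | starting material
6 | 1-[2,4-bis(methoxymethoxy)-6-(3-methylbut-2-enyloxy)phenyl]-2-methylpropan-1-one | COCOc1cc(OCC=C(C)C)c(C(=O)C(C)C)c(OCOC)c1 | intermediate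
7 | 3,5-bis(methoxymethoxy)-6-(2-methylbut-3-en-2-yl)-2-(2-methylpropanoyl)cyclohexa-2,4-dien-1-one (racemic, not isolated) | O=C1C(C(C)(C)C=C)C(OCOC)=CC(OCOC)=C1C(=O)C(C)C | intermediate
8 | 3,5-bis(methoxymethoxy)-4-(3-methylbut-2-enyl)-2-(2-methylpropanoyl)cyclohexa-2,5-dien-1-one (racemic, not isolated) | O=C1C=C(OCOC)C(CC=C(C)C)C(OCOC)=C1C(=O)C(C)C | intermediate
9 | 1-[6-hydroxy-2,4-bis(methoxymethoxy)-3-(3-methylbut-2-enyl)phenyl]-2-methylpropan-1-one | COCOc1cc(O)c(C(=O)C(C)C)c(OCOC)c1CC=C(C)C | intermediate
10 | 1-[6-methoxy-2,4-bis(methoxymethoxy)-3-(3-methylbut-2-enyl)phenyl]-2-methylpropan-1-one | COCOc1cc(OC)c(C(=O)C(C)C)c(OCOC)c1CC=C(C)C | intermediate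
11 | 1-[2,4-dihydroxy-6-methoxy-3-(3-methylbut-2-enyl)phenyl]-2-methylpropan-1-one | COc1cc(O)c(CC=C(C)C)c(O)c1C(=O)C(C)C | intermediate
12 | 1-[3-[(dimethylamino)methyl]-4,6-dihydroxy-2-methoxy-5-(3-methylbut-2-enyl)phenyl]-2-methylpropan-1-one | COc1c(CN(C)C)c(O)c(CC=C(C)C)c(O)c1C(=O)C(C)C | intermediate
13 | Meldrum's acid (2,2-dimethyl-1,3-dioxane-4,6-dione) | CC1(C)OC(=O)CC(=O)O1 | starting material
14 | 3-hydroxy-5-methoxy-6-methylidene-2-(3-methylbut-2-enyl)-4-(2-methylpropanoyl)cyclohexa-2,4-dien-1-one (not isolated) | C=C1C(=O)C(CC=C(C)C)=C(O)C(C(=O)C(C)C)=C1OC | intermediate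
15 | 5-{[2,4-dihydroxy-6-methoxy-5-(2-methylpropanoyl)-3-(3-methylbut-2-enyl)phenyl]methyl}-2,2-dimethyl-1,3-dioxane-4,6-dione (not isolated) | COc1c(CC2C(=O)OC(C)(C)OC2=O)c(O)c(CC=C(C)C)c(O)c1C(=O)C(C)C | intermediate
16 | 7-hydroxy-5-methoxy-6-(2-methylpropanoyl)-8-(3-methylbut-2-enyl)-2-oxochromane-3-carboxylic acid (racemic) | COc1c(C(=O)C(C)C)c(O)c(CC=C(C)C)c2OC(=O)C(C(=O)O)Cc12 | intermediate
17 | 7-hydroxy-5-methoxy-6-(2-methylpropanoyl)-8-(3-methylbut-2-enyl)-2-oxochromane-3-carbonyl chloride (racemic) | COc1c(C(=O)C(C)C)c(O)c(CC=C(C)C)c2OC(=O)C(C(=O)Cl)Cc12 | intermediate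
18 | pentan-3-one | CCC(=O)CC | starting material
19 | (Z)-trimethyl(pent-2-en-3-yloxy)silane | C/C=C(/CC)O[Si](C)(C)C | intermediate
20 | 7-hydroxy-5-methoxy-6-(2-methylpropanoyl)-8-(3-methylbut-2-enyl)-3-(oxomethylidene)chroman-2-one (not isolated) | COc1c(C(=O)C(C)C)c(O)c(CC=C(C)C)c2OC(=O)C(=C=O)Cc12 | intermediate
21 | 7-hydroxy-5-methoxy-3-(2-methyl-3-oxopentanoyl)-6-(2-methylpropanoyl)-8-(3-methylbut-2-enyl)chroman-2-one (stereoisomer mixture, not isolated) | COc1c(C(=O)C(C)C)c(O)c(CC=C(C)C)c2OC(=O)C(C(=O)C(C)C(=O)CC)Cc12 | intermediate
22 | 6-ethyl-4-hydroxy-3-{[2,4-dihydroxy-6-methoxy-5-(2-methylpropanoyl)-3-(3-methylbut-2-enyl)phenyl]methyl}-5-methylpyran-2-one (CNP0149198.0) | CCc1oc(=O)c(Cc2c(O)c(CC=C(C)C)c(O)c(C(=O)C(C)C)c2OC)c(O)c1C | target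

**Step count**
- Total steps: 11.
- Longest linear sequence: 10 (steps 1–9 and 11, from phloroglucinol). Step 10 is a one-step side branch.

**Steps most likely to fail**

1. **Step 11.**
   - Risk: Self-condensation of the ketene or O-acylation of the enol ether may outrun C-acylation. The lactone may also be slow to hand over its acyl group, so that the open-chain dioxo ester is cleaved by a retro-Claisen process on work-up. Prolonged contact with base could scramble the bridge by retro-Michael fragmentation.
   - Fallback (known chemistry only): the pyrone is made first and the two rings are joined through the quinone methide. Silyl enol ether 19 is condensed with malonyl dichloride (Et2O, −78 °C to rt) to give 6-ethyl-4-hydroxy-5-methylpyran-2-one F1. Mannich base 12 is then heated with it (dioxane, 90 °C), so that quinone methide 14 is trapped at C3 of the hydroxypyrone by Michael addition.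
   - This path sets out from 12 and 19 and comes back at 22.

2. **Step 9.**
   - Risk: Premature loss of HCl from the acid chloride before the trap is present would lead to ketene self-condensation. Decarboxylation of the half ester during activation would remove the acyl donor.
   - Fallback: a storable active ester and a magnesium enolate replace the acid chloride and the silyl enol ether. Acid 16 is esterified with pentafluorophenol (DCC, EtOAc, 0 °C) to give pentafluorophenyl 7-hydroxy-5-methoxy-6-(2-methylpropanoyl)-8-(3-methylbut-2-enyl)-2-oxochromane-3-carboxylate F2. This acylates pentan-3-one 18 at carbon under soft enolisation (MgBr2·OEt2, iPr2NEt, CH2Cl2, rt).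
   - This path sets out from 16 and comes back at 21, which should close to 22 under the same amine base.

3. **Step 8.**
   - Risk: Amine elimination may be sluggish and the Michael adduct may revert. The malonic half ester may also decarboxylate during the thermal lactonisation.
   - Fallback: the lactone acid is built at a higher oxidation level and reduced in the cold.
     - Ketone 11 is ortho-formylated (MgCl2, Et3N, paraformaldehyde, MeCN, reflux) to give 2,4-dihydroxy-6-methoxy-5-(2-methylpropanoyl)-3-(3-methylbut-2-enyl)benzaldehyde F3.
     - Knoevenagel condensation with Meldrum's acid 13 and spontaneous lactonisation (cat. piperidinium acetate, EtOH, rt) give 7-hydroxy-5-methoxy-6-(2-methylpropanoyl)-8-(3-methylbut-2-enyl)-2-oxochromene-3-carboxylic acid F4, which cannot decarboxylate easily.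
     - Conjugate reduction (NaBH4, pyridine, 0 °C) saturates C3–C4.
   - This path sets out from 11 and comes back at 16.

**Further compounds**
F1 | step 11 | 6-ethyl-4-hydroxy-5-methylpyran-2-one | CCc1oc(=O)cc(O)c1C
F2 | step 9 | pentafluorophenyl 7-hydroxy-5-methoxy-6-(2-methylpropanoyl)-8-(3-methylbut-2-enyl)-2-oxochromane-3-carboxylate (racemic) | COc1c(C(=O)C(C)C)c(O)c(CC=C(C)C)c2OC(=O)C(C(=O)Oc3c(F)c(F)c(F)c(F)c3F)Cc12
F3 | step 8 | 2,4-dihydroxy-6-methoxy-5-(2-methylpropanoyl)-3-(3-methylbut-2-enyl)benzaldehyde | COc1c(C=O)c(O)c(CC=C(C)C)c(O)c1C(=O)C(C)C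
F4 | step 8 | 7-hydroxy-5-methoxy-6-(2-methylpropanoyl)-8-(3-methylbut-2-enyl)-2-oxochromene-3-carboxylic acid | COc1c(C(=O)C(C)C)c(O)c(CC=C(C)C)c2OC(=O)C(C(=O)O)=Cc12
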